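**Retrosynthetic overview**
- Target ⇐ fluoride cleavage of three aryl triisopropylsilyl (TIPS) ethers on the fully assembled skeleton.
- Exocyclic (Z)-arylidene (aryl–C bond and C=C) ⇐ palladium carbene coupling of a 4-formyl-tetrahydrofuran with a protected 4-bromoguaiacol.
- 2-Aryl-3-(acyloxymethyl)-4-formyl-tetrahydrofuran ⇐ pinacol-terminated Prins reaction of an aryl aldehyde with an (R)-allylic 1,2-diol: a six-membered oxacycle (tetrahydropyranyl cation) closes first and contracts by a 1,2-shift to the tetrahydrofuran, the only ring made, setting C2 and C3.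
- Allylic diol ⇐ cross-metathesis of (R)-but-3-ene-1,2-diol with allyl 4-silyloxybenzoate (aryl bromide + allyl chloroformate).
- Both guaiacyl units ⇐ one silyl-protected 4-bromoguaiacol (catechol: O-methylation, bromination, silylation), formylated for the aldehyde partner.

Assumptions: (R)-but-3-ene-1,2-diol and (4-bromophenoxy)triisopropylsilane are bought; chirality transfer in step 7 follows the chair with the tin-bound carbinol oxygen axial, so the (R)-diol gives the (2R,3S) series (the (S)-diol is used instead if the opposite sense is found).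

**Route**

Step 1
Reactants: 1 catechol (benzene-1,2-diol)
Product: 2 guaiacol (2-methoxyphenol)
Conditions: MeI (1.0 equiv), K2CO3 (1.0 equiv), acetone, reflux
Reagents that add atoms: iodomethane (CI)
Why: Williamson O-methylation; the catechol monoanion is alkylated once and the remaining hydroxyl is much less acidic, so one equivalent of MeI gives mainly guaiacol, which is freed from veratrole and catechol by base extraction and distillation.

Step 2
Reactants: 2 guaiacol
Product: 3 4-bromo-2-methoxyphenol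
Conditions: NBS (1.0 equiv), MeCN, 0 °C to rt
Reagents that add atoms: N-bromosuccinimide (O=C1CCC(=O)N1Br)
Why: Electrophilic aromatic bromination; the free hydroxyl is the stronger para director, so bromine enters para to OH and meta to OMe, the position that later carries carbon in both guaiacyl units.

Step 3
Reactants: 3 4-bromo-2-methoxyphenol
Product: 4 (4-bromo-2-methoxyphenoxy)triisopropylsilane
Conditions: TIPSCl, imidazole, DMF, rt
Reagents that add atoms: triisopropylsilyl chloride (CC(C)[Si](Cl)(C(C)C)C(C)C)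
Why: Phenol silylation; the TIPS ether tolerates n-BuLi, SnCl4 at low temperature and carbonate base, and is removed by fluoride at the end.

Step 4
Reactants: 4 (4-bromo-2-methoxyphenoxy)triisopropylsilane
Product: 6 3-methoxy-4-[(triisopropylsilyl)oxy]benzaldehyde, via aryllithium 5 (not isolated)
Conditions: n-BuLi, THF, −78 °C; DMF; H2O
Reagents that add atoms: N,N-dimethylformamide (CN(C)C=O)
Why: Bromine–lithium exchange followed by Bouveault formylation of the aryllithium.

Step 5
Reactants: 7 (4-bromophenoxy)triisopropylsilane; 8 allyl chloroformate (prop-2-en-1-yl carbonochloridate)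
Product: 10 prop-2-en-1-yl 4-[(triisopropylsilyl)oxy]benzoate, via aryllithium 9 (not isolated)
Conditions: n-BuLi, THF, −78 °C; then inverse addition to 8 (1.5 equiv), THF, −78 °C
Reagents that add atoms: none
Why: Bromine–lithium exchange and acylation of the aryllithium by the chloroformate; inverse addition to excess chloroformate at −78 °C keeps the ester from a second addition.

Step 6
Reactants: 10 prop-2-en-1-yl 4-[(triisopropylsilyl)oxy]benzoate; 11 (R)-but-3-ene-1,2-diol
Product: 12 (2E,4R)-4,5-dihydroxypent-2-en-1-yl 4-[(triisopropylsilyl)oxy]benzoate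
Conditions: second-generation Hoveyda–Grubbs catalyst RuCl2(H2IMes)(=CH-C6H4-2-OiPr) (5 mol%), 1,4-benzoquinone (10 mol%), 10 (2.5 equiv), CH2Cl2, 40 °C
Reagents that add atoms: none
Why: Olefin cross-metathesis between the fast-dimerising allyl ester and the secondary allylic alcohol; it is E-selective under thermodynamic control, leaves the carbinol stereocentre untouched, and the E geometry is what later fixes the 2,3-trans relationship.

Step 7
Reactants: 12 (2E,4R)-4,5-dihydroxypent-2-en-1-yl 4-[(triisopropylsilyl)oxy]benzoate; 6 3-methoxy-4-[(triisopropylsilyl)oxy]benzaldehyde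
Product: 15 [(2R,3S,4R)-4-formyl-2-{3-methoxy-4-[(triisopropylsilyl)oxy]phenyl}oxolan-3-yl]methyl 4-[(triisopropylsilyl)oxy]benzoate, via dioxolane acetal 13 (not isolated), via tetrahydropyranyl cation 14 (not isolated)
Conditions: PPTS (5 mol%), 4 Å MS, CH2Cl2, rt; then SnCl4 (2 equiv), −78 to −30 °C; aq NaHCO3
Reagents that add atoms: none
Why: Pinacol-terminated Prins cyclisation (Overman): SnCl4 opens acetal 13 to the (E)-oxocarbenium ion, which closes on the E alkene through a chair with aryl and acyloxymethyl equatorial (hence 2,3-trans) and the tin alkoxide axial, so the (R)-carbinol selects the chair giving 2R,3S; cation 14 then contracts by 1,2-shift of the ring CH2–O carbon onto the cationic centre, pushed by the alkoxide, to the formyl-tetrahydrofuran with the formyl group trans to the acyloxymethyl group.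

Step 8
Reactants: 15 [(2R,3S,4R)-4-formyl-2-{3-methoxy-4-[(triisopropylsilyl)oxy]phenyl}oxolan-3-yl]methyl 4-[(triisopropylsilyl)oxy]benzoate; 4 (4-bromo-2-methoxyphenoxy)triisopropylsilane
Product: 18 [(2R,3S,4Z)-2-{3-methoxy-4-[(triisopropylsilyl)oxy]phenyl}-4-({3-methoxy-4-[(triisopropylsilyl)oxy]phenyl}methylidene)oxolan-3-yl]methyl 4-[(triisopropylsilyl)oxy]benzoate, via sulfonylhydrazone 16 (not isolated), via diazoalkane 17 (not isolated)
Conditions: 2-(CF3)C6H4SO2NHNH2 (1.05 equiv), 1,4-dioxane, rt; then 4 (1.2 equiv), Pd2(dba)3 (2.5 mol%), XPhos (10 mol%), Cs2CO3 (2.5 equiv), 40 °C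
Reagents that add atoms: none
Why: Proposed new method: a Barluenga-type arylidenation run at 40 °C, in which the electron-poor 2-(trifluoromethyl)benzenesulfonylhydrazone 16 is deprotonated by Cs2CO3 and loses sulfinate to give diazoalkane 17, which ArPd(XPhos)Br (from oxidative addition of 4) traps as a palladium carbene; aryl migration from palladium to the carbene carbon and syn β-hydride elimination of the only β-hydrogen (ring C4) give the exocyclic styrene with the aryl turned away from the substituted C3 (Z), while the low temperature and carbonate base spare the benzoate, the silyl ethers and the ring; closest known reaction type is the Pd-catalysed cross-coupling of N-tosylhydrazones with aryl halides at 90–110 °C with LiOtBu, together with low-temperature diazo release from N-triftosylhydrazones in silver and rhodium carbene chemistry.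

Step 9
Reactants: 18 [(2R,3S,4Z)-2-{3-methoxy-4-[(triisopropylsilyl)oxy]phenyl}-4-({3-methoxy-4-[(triisopropylsilyl)oxy]phenyl}methylidene)oxolan-3-yl]methyl 4-[(triisopropylsilyl)oxy]benzoate
Product: 19 [(2R,3S,4Z)-2-(4-hydroxy-3-methoxyphenyl)-4-[(4-hydroxy-3-methoxyphenyl)methylidene]oxolan-3-yl]methyl 4-hydroxybenzoate (target CNP0134275.2)
Conditions: TBAF (3.3 equiv), AcOH (3.3 equiv), THF, 0 °C to rt
Reagents that add atoms: none
Why: Fluoride cleavage of the three aryl silyl ethers; the acetic acid buffer keeps the phenoxides from attacking the alkyl benzoate, and no stereocentre or the alkene is touched.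

**Compound list**

1 | catechol (benzene-1,2-diol) | Oc1ccccc1O | starting material
2 | guaiacol (2-methoxyphenol) | COc1ccccc1O | intermediate
3 | 4-bromo-2-methoxyphenol | COc1cc(Br)ccc1O | intermediate
4 | (4-bromo-2-methoxyphenoxy)triisopropylsilane | COc1cc(Br)ccc1O[Si](C(C)C)(C(C)C)C(C)C | intermediate
5 | {3-methoxy-4-[(triisopropylsilyl)oxy]phenyl}lithium (not isolated) | [Li]c1ccc(O[Si](C(C)C)(C(C)C)C(C)C)c(OC)c1 | intermediate
6 | 3-methoxy-4-[(triisopropylsilyl)oxy]benzaldehyde | COc1cc(C=O)ccc1O[Si](C(C)C)(C(C)C)C(C)C | intermediate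
7 | (4-bromophenoxy)triisopropylsilane | Brc1ccc(O[Si](C(C)C)(C(C)C)C(C)C)cc1 | starting material
8 | allyl chloroformate (prop-2-en-1-yl carbonochloridate) | C=CCOC(Cl)=O | starting material
9 | {4-[(triisopropylsilyl)oxy]phenyl}lithium (not isolated) | [Li]c1ccc(O[Si](C(C)C)(C(C)C)C(C)C)cc1 | intermediate
10 | prop-2-en-1-yl 4-[(triisopropylsilyl)oxy]benzoate | C=CCOC(=O)c1ccc(O[Si](C(C)C)(C(C)C)C(C)C)cc1 | intermediate
11 | (R)-but-3-ene-1,2-diol | OC[C@H](O)C=C | starting material
12 | (2E,4R)-4,5-dihydroxypent-2-en-1-yl 4-[(triisopropylsilyl)oxy]benzoate | OC[C@H](O)/C=C/COC(=O)c1ccc(O[Si](C(C)C)(C(C)C)C(C)C)cc1 | intermediate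
13 | (2E)-3-[(4R)-2-{3-methoxy-4-[(triisopropylsilyl)oxy]phenyl}-1,3-dioxolan-4-yl]prop-2-en-1-yl 4-[(triisopropylsilyl)oxy]benzoate, both epimers at the acetal carbon (not isolated) | COc1cc(C2OC[C@@H](/C=C/COC(=O)c3ccc(O[Si](C(C)C)(C(C)C)C(C)C)cc3)O2)ccc1O[Si](C(C)C)(C(C)C)C(C)C | intermediate
14 | zwitterionic (3R,5S,6R)-tetrahydropyran-4-ylium cation: 6-aryl (equatorial), 5-(aroyloxymethyl) (equatorial), 3-O–SnCl4 alkoxide (axial), cationic C4 (not isolated) | Cl[Sn-](Cl)(Cl)(Cl)O[C@H]1CO[C@@H](c2ccc(O[Si](C(C)C)(C(C)C)C(C)C)c(OC)c2)[C@H](COC(=O)c2ccc(O[Si](C(C)C)(C(C)C)C(C)C)cc2)[CH+]1 | intermediate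
15 | [(2R,3S,4R)-4-formyl-2-{3-methoxy-4-[(triisopropylsilyl)oxy]phenyl}oxolan-3-yl]methyl 4-[(triisopropylsilyl)oxy]benzoate (2,3-trans, 3,4-trans) | O=C[C@H]1CO[C@@H](c2ccc(O[Si](C(C)C)(C(C)C)C(C)C)c(OC)c2)[C@@H]1COC(=O)c1ccc(O[Si](C(C)C)(C(C)C)C(C)C)cc1 | intermediate
16 | 2-(trifluoromethyl)benzenesulfonylhydrazone of aldehyde 15, (2R,3S,4S) by CIP with unchanged spatial arrangement (not isolated) | FC(F)(F)c1ccccc1S(=O)(=O)NN=C[C@H]1CO[C@@H](c2ccc(O[Si](C(C)C)(C(C)C)C(C)C)c(OC)c2)[C@@H]1COC(=O)c1ccc(O[Si](C(C)C)(C(C)C)C(C)C)cc1 | intermediate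
17 | [(2R,3S,4S)-4-(diazomethyl)-2-{3-methoxy-4-[(triisopropylsilyl)oxy]phenyl}oxolan-3-yl]methyl 4-[(triisopropylsilyl)oxy]benzoate (not isolated) | [N-]=[N+]=C[C@H]1CO[C@@H](c2ccc(O[Si](C(C)C)(C(C)C)C(C)C)c(OC)c2)[C@@H]1COC(=O)c1ccc(O[Si](C(C)C)(C(C)C)C(C)C)cc1 | intermediate
18 | [(2R,3S,4Z)-2-{3-methoxy-4-[(triisopropylsilyl)oxy]phenyl}-4-({3-methoxy-4-[(triisopropylsilyl)oxy]phenyl}methylidene)oxolan-3-yl]methyl 4-[(triisopropylsilyl)oxy]benzoate | COc1cc(/C=C2\CO[C@@H](c3ccc(O[Si](C(C)C)(C(C)C)C(C)C)c(OC)c3)[C@@H]2COC(=O)c2ccc(O[Si](C(C)C)(C(C)C)C(C)C)cc2)ccc1O[Si](C(C)C)(C(C)C)C(C)C | intermediate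
19 | [(2R,3S,4Z)-2-(4-hydroxy-3-methoxyphenyl)-4-[(4-hydroxy-3-methoxyphenyl)methylidene]oxolan-3-yl]methyl 4-hydroxybenzoate | COc1cc(/C=C2\CO[C@@H](c3ccc(O)c(OC)c3)[C@@H]2COC(=O)c2ccc(O)cc2)ccc1O | target

**Step count and risks**

Total steps: 9. Longest linear sequence: 7 steps (steps 1, 2, 3, 4, 7, 8, 9; catechol to target).

Risk 1 (step 7, Prins–pinacol ring contraction). The aryl-stabilised oxocarbenium ion and the ester-deactivated alkene may react slowly. A hydride shift in cation 14 would give a tetrahydropyran-3-one. The sense and fidelity of chirality transfer from a secondary carbinol rest on the stated assumption. Fallback, setting out from aldehyde 6 and coming back at 18 (it also replaces step 8): iridium-catalysed anti-selective carbonyl (hydroxymethyl)allylation of 6 with 4-vinyl-1,3-dioxolan-2-one ([Ir(cod)Cl]2, SEGPHOS-type bisphosphine, 4-cyano-3-nitrobenzoic acid, K3PO4, i-PrOH, THF, 60 °C) gives, with both stereocentres set by the catalyst, the (1R,2S)-2-ethenyl-1-arylpropane-1,3-diol F2. Alkoxycarbonylation of bromide 7 at the primary hydroxyl (Pd(OAc)2, Xantphos, CO 1 atm, Et3N, toluene, 80 °C) gives the mono-ester F3. A Heck reaction with bromide 4 (Pd(OAc)2, P(o-tol)3, Et3N, DMF, 90 °C) gives the (E)-styrene F4. MOMCl and i-Pr2NEt give the methoxymethyl ether F5. Catalytic TMSOTf in CH2Cl2 at −78 °C ionises F5 to the formaldehyde oxocarbenium ion, the styrene closes the five-membered ring in a Prins reaction, and the p-silyloxybenzyl cation loses the C4 proton to give 18.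

Risk 2 (step 8, the proposed new arylidenation). Carbene dimerisation or azine formation, an E/Z mixture, or Pd–H migration of the alkene into the ring may occur. Fallback with known chemistry, setting out from aldehyde 15 and coming back at 18: aryllithium 5 (made from 4 as in step 4) is added to 15 in THF at −78 °C, where the aldehyde reacts far faster than the electron-rich benzoate, to give the benzylic alcohol F6 as a mixture of carbinol epimers. CSA (5 mol%) in toluene at 50 °C then dehydrates F6 through the p-silyloxybenzyl cation, whose only β-hydrogen sits on C4, under thermodynamic control to the Z alkene 18.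

Risk 3 (step 6, cross-metathesis on the free allylic diol). An E/Z mixture, ruthenium hydride isomerisation of the allylic alcohol to a ketone, and homodimers are possible. Fallback, setting out from diol 11 (with aldehyde 6) and coming back at acetal 13: 11 and 6 are condensed first (PPTS, 4 Å MS, CH2Cl2, rt) to the vinyl dioxolane F1. Cross-metathesis of F1 with 10 under the same ruthenium catalyst gives 13, now isolated and freed from the Z isomer by chromatography, and the SnCl4 stage of step 7 follows.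

**Further compounds**

F1 | step 6 | (4R)-4-ethenyl-2-{3-methoxy-4-[(triisopropylsilyl)oxy]phenyl}-1,3-dioxolane (acetal epimers) | COc1cc(C2OC[C@@H](C=C)O2)ccc1O[Si](C(C)C)(C(C)C)C(C)C
F2 | step 7 | (1R,2S)-2-ethenyl-1-{3-methoxy-4-[(triisopropylsilyl)oxy]phenyl}propane-1,3-diol | O[C@@H](c1ccc(O[Si](C(C)C)(C(C)C)C(C)C)c(OC)c1)[C@H](CO)C=C
F3 | step 7 | (2S)-2-[(R)-hydroxy{3-methoxy-4-[(triisopropylsilyl)oxy]phenyl}methyl]but-3-en-1-yl 4-[(triisopropylsilyl)oxy]benzoate | O[C@@H](c1ccc(O[Si](C(C)C)(C(C)C)C(C)C)c(OC)c1)[C@H](COC(=O)c1ccc(O[Si](C(C)C)(C(C)C)C(C)C)cc1)C=C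
F4 | step 7 | (2S,3E)-2-[(R)-hydroxy{3-methoxy-4-[(triisopropylsilyl)oxy]phenyl}methyl]-4-{3-methoxy-4-[(triisopropylsilyl)oxy]phenyl}but-3-en-1-yl 4-[(triisopropylsilyl)oxy]benzoate | O[C@@H](c1ccc(O[Si](C(C)C)(C(C)C)C(C)C)c(OC)c1)[C@H](COC(=O)c1ccc(O[Si](C(C)C)(C(C)C)C(C)C)cc1)/C=C/c1ccc(O[Si](C(C)C)(C(C)C)C(C)C)c(OC)c1
F5 | step 7 | (2S,3E)-2-[(R)-(methoxymethoxy){3-methoxy-4-[(triisopropylsilyl)oxy]phenyl}methyl]-4-{3-methoxy-4-[(triisopropylsilyl)oxy]phenyl}but-3-en-1-yl 4-[(triisopropylsilyl)oxy]benzoate | COCO[C@@H](c1ccc(O[Si](C(C)C)(C(C)C)C(C)C)c(OC)c1)[C@H](COC(=O)c1ccc(O[Si](C(C)C)(C(C)C)C(C)C)cc1)/C=C/c1ccc(O[Si](C(C)C)(C(C)C)C(C)C)c(OC)c1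
F6 | step 8 | [(2R,3S,4R)-4-(hydroxy{3-methoxy-4-[(triisopropylsilyl)oxy]phenyl}methyl)-2-{3-methoxy-4-[(triisopropylsilyl)oxy]phenyl}oxolan-3-yl]methyl 4-[(triisopropylsilyl)oxy]benzoate (carbinol epimers) | OC(c1ccc(O[Si](C(C)C)(C(C)C)C(C)C)c(OC)c1)[C@H]1CO[C@@H](c2ccc(O[Si](C(C)C)(C(C)C)C(C)C)c(OC)c2)[C@@H]1COC(=O)c1ccc(O[Si](C(C)C)(C(C)C)C(C)C)cc1
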